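Ring C is not grown from an acetophenone or a chalcone but cut at three bonds at once: C4a–C4, C4–C3 and O1–C2. One palladium-catalysed carbonylative annulation joins iodophloroglucinol triacetate, carbon monoxide (the future C4) and 4-benzyloxy-3-hydroxyphenylacetylene and closes the γ-pyrone in the same flask. The step exploits the local twofold symmetry of ring A about its C4a···C7 axis: O1 and O5 are equivalent until closure, so no regiochemical choice exists. The new C4=O then chelates 5-OH, which leaves only 7-OH and 3'-OH open to sulfation, while the benzyl ether carried in by the alkyne masks 4'-OH.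

Key step: step 5

Remark: the target has no stereocentre, stereogenic axis or configurable double bond; it is achiral, so no enantiomer has to be selected.
Remark: the sulfate monoesters of the last two steps are drawn in the neutral hydrogen sulfate form of the target SMILES; at the bench they are carried as sodium salts, and the acid form is set free only at the very end on a cold H+ resin.

Step 1
Reactants: 1 phloroglucinol (benzene-1,3,5-triol)
Product: 2 2-iodobenzene-1,3,5-triol
Conditions: I2 (1.0 equiv), NaHCO3 (1.1 equiv), THF–H2O, 0 °C; crude product taken on at once
Reagents that add atoms: iodine, II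
Why: Electrophilic aromatic iodination of a phenoxide-activated arene whose three C–H positions are equivalent, so only the degree of iodination has to be held, by stoichiometry and low temperature.

Step 2
Reactants: 2 2-iodobenzene-1,3,5-triol
Product: 3 2-iodobenzene-1,3,5-triyl triacetate
Conditions: Ac2O (3.5 equiv), pyridine, cat. DMAP, CH2Cl2, 0 °C to rt
Reagents that add atoms: acetic anhydride, CC(=O)OC(C)=O
Why: Routine phenol O-acetylation, which should turn the labile iodotriol into a storable triester and lower the electron density of the ring for the later oxidative addition.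

Step 3
Reactants: 4 3,4-dihydroxybenzaldehyde
Product: 5 4-(benzyloxy)-3-hydroxybenzaldehyde
Conditions: BnBr (1.0 equiv), NaHCO3 (1.2 equiv), DMF, 40 °C
Reagents that add atoms: benzyl bromide, BrCc1ccccc1
Why: Williamson etherification under a weak base that ionises only the more acidic 4-OH (para to the formyl group, a vinylogous acid), which fixes the 3'/4' differentiation of the target at the fragment stage.

Step 4
Reactants: 5 4-(benzyloxy)-3-hydroxybenzaldehyde
Product: 6 2-(benzyloxy)-5-ethynylphenol
Conditions: dimethyl (1-diazo-2-oxopropyl)phosphonate (1.3 equiv), K2CO3 (3 equiv), MeOH, rt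
Reagents that add atoms: dimethyl (1-diazo-2-oxopropyl)phosphonate, COP(=O)(OC)C(=[N+]=[N-])C(C)=O
Why: Seyferth–Gilbert homologation in its Ohira–Bestmann form, which tolerates a free phenol when extra base is supplied, the phenoxide being meta to the aldehyde and therefore not deactivating it by conjugation.

Step 5
Reactants: 3 2-iodobenzene-1,3,5-triyl triacetate; 6 2-(benzyloxy)-5-ethynylphenol; 7 carbon monoxide
Product: 10 4'-O-benzylluteolin (2-[4-(benzyloxy)-3-hydroxyphenyl]-5,7-dihydroxy-4H-chromen-4-one), via ynone triacetate 8 (not isolated), via diethylamino enaminone 9 (not isolated)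
Conditions: PdCl2(dppf) (5 mol %), CO (5 bar), Et2NH–DMF (1:1, degassed, no copper), 60 °C
Reagents that add atoms: carbon monoxide, [C-]#[O+] (reactant 7); diethylamine, CCNCC (atoms held only in intermediate 9 and released again on ring closure)
Why: Pd(0) adds oxidatively to the C–I bond of 3, CO inserts to give an aroyl-palladium(II) species, and copper-free alkynylation with 6 (deprotonated by Et2NH) followed by reductive elimination forges C4a–C4 and C4–C3 in ynone 8; Et2NH then cleaves the three aryl acetates by aminolysis and adds to the ynone to give push–pull enaminone 9, whose ortho-phenol displaces the amine at C2 to form O1–C2. The closest known reaction type is the palladium-catalysed carbonylative annulation of o-iodophenols or their acetates with terminal arylacetylenes in diethylamine, that is, a carbonylative Sonogashira coupling followed by oxa-Michael closure. The single ring closed, the γ-pyrone ring C, forms by a 6-endo-trig addition–elimination on 9 (formally the 6-endo-dig mode of 8), and the 5-exo-dig mode that would lead to the aurone skeleton is shut off because the amine places the leaving group on C2 alone. No stereocentre is created, and the geometry of the C=C bond in 9 is of no consequence, since the push–pull alkene rotates freely and is consumed. The step needs CO uptake to outrun direct alkynylation and amine capture of the aroyl-palladium: the absence of copper, a CO-saturated medium and the two ortho-acetoxy groups, which speed insertion by steric relief and shield the acyl carbon from the bulky secondary amine but not from the slim alkyne, should secure this. Site selectivity of closure is no issue because the two ortho oxygens of 8 are symmetry-equivalent (one becomes O1, the other the chelated 5-OH), the remote 3'-OH cannot reach the ynone, and the benzyl ether is inert.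

Step 6
Reactants: 10 4'-O-benzylluteolin
Product: 11 4'-O-benzylluteolin 7,3'-bis(hydrogen sulfate)
Conditions: SO3·pyridine (3 equiv), pyridine, 0 °C to rt; Dowex 50W (Na+ form); C18 or Sephadex LH-20
Reagents that add atoms: sulfur trioxide–pyridine complex, O=S(=O)([O-])[n+]1ccccc1
Why: Phenol O-sulfation with an amine–SO3 complex, in which the acidic 7-OH and the free 3'-OH should react at room temperature, whereas 5-OH, locked in a six-membered hydrogen bond to C4=O, needs forcing conditions and 4'-O is blocked as its benzyl ether.

Step 7
Reactants: 11 4'-O-benzylluteolin 7,3'-bis(hydrogen sulfate)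
Product: 12 luteolin 7,3'-disulfate
Conditions: H2 (1 atm), 10% Pd/C, MeOH–H2O, rt; filter; Dowex 50W (H+ form), 0–5 °C; freeze-dry
Reagents that add atoms: none
Why: Catalytic hydrogenolysis of a phenolic benzyl ether, under which aryl sulfates held as neutral sodium salts are inert and the pyrone C2=C3 bond should not be reduced at 1 atm, followed by a short cold pass through H+ resin to give the acid form drawn in the target.

Compound list
1 | phloroglucinol (benzene-1,3,5-triol) | Oc1cc(O)cc(O)c1 | starting material
2 | 2-iodobenzene-1,3,5-triol | Oc1cc(O)c(I)c(O)c1 | intermediate
3 | 2-iodobenzene-1,3,5-triyl triacetate | CC(=O)Oc1cc(OC(C)=O)c(I)c(OC(C)=O)c1 | intermediate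
4 | 3,4-dihydroxybenzaldehyde | O=Cc1ccc(O)c(O)c1 | starting material
5 | 4-(benzyloxy)-3-hydroxybenzaldehyde | O=Cc1ccc(OCc2ccccc2)c(O)c1 | intermediate
6 | 2-(benzyloxy)-5-ethynylphenol | C#Cc1ccc(OCc2ccccc2)c(O)c1 | intermediate
7 | carbon monoxide | [C-]#[O+] | starting material
8 | ynone triacetate, 2-{3-[4-(benzyloxy)-3-hydroxyphenyl]prop-2-ynoyl}benzene-1,3,5-triyl triacetate | CC(=O)Oc1cc(OC(C)=O)c(C(=O)C#Cc2ccc(OCc3ccccc3)c(O)c2)c(OC(C)=O)c1 | intermediate (not isolated)
9 | diethylamino enaminone, (E)-3-[4-(benzyloxy)-3-hydroxyphenyl]-3-(diethylamino)-1-(2,4,6-trihydroxyphenyl)prop-2-en-1-one | CCN(CC)/C(=C/C(=O)c1c(O)cc(O)cc1O)c1ccc(OCc2ccccc2)c(O)c1 | intermediate (not isolated)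
10 | 4'-O-benzylluteolin, 2-[4-(benzyloxy)-3-hydroxyphenyl]-5,7-dihydroxy-4H-chromen-4-one | O=c1cc(-c2ccc(OCc3ccccc3)c(O)c2)oc2cc(O)cc(O)c12 | intermediate
11 | 4'-O-benzylluteolin 7,3'-bis(hydrogen sulfate) | O=c1cc(-c2ccc(OCc3ccccc3)c(OS(=O)(=O)O)c2)oc2cc(OS(=O)(=O)O)cc(O)c12 | intermediate
12 | luteolin 7,3'-disulfate | O=c1cc(-c2ccc(O)c(OS(=O)(=O)O)c2)oc2cc(OS(=O)(=O)O)cc(O)c12 | target

Total step count: 7
Longest linear sequence: 5 steps (1 → 2 → 3 → 10 → 11 → 12; the branch 4 → 5 → 6 → 10 → 11 → 12 is equally long)

Steps most likely to fail

Step 5. The acetates may be lost before palladium has engaged the doubly ortho-flanked C–I bond. Oxidative addition to the then very electron-rich ring would slow down. Amine capture of the acyl-palladium, hydrodeiodination or coupling without CO uptake could then overtake the annulation. The fallback uses no palladium and no CO and takes C4 from an ester carbon instead. It sets out from aldehyde 5. Roskamp homologation with ethyl diazoacetate (cat. SnCl2 or NbCl5, CH2Cl2, rt) should give ethyl 3-[4-(benzyloxy)-3-hydroxyphenyl]-3-oxopropanoate F1. This β-keto ester is then heated neat with phloroglucinol 1 (about 240 °C, a few minutes, microwave or sand bath). Thermal loss of alcohol gives an aroylketene that C-acylates the phloroglucinol, and the resulting 1,3-diketone cyclodehydrates. The fallback comes back to the route at 10.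

Step 6. Sulfation may spill over to the chelated 5-OH or stall at the 3'-OH crowded by the neighbouring benzyl ether, giving ionic mixtures that resist separation. The fallback replaces direct sulfation by masked, neutral sulfate diesters. It sets out from 10. Treatment with 2,2,2-trichloroethyl chlorosulfate (2.2 equiv), Et3N and DMAP in THF (0 °C to rt) should give 4'-O-benzylluteolin 7,3'-bis(2,2,2-trichloroethyl sulfate) F2, which can be purified on silica from under- and over-reacted material. Reductive fragmentation of both trichloroethyl esters with zinc dust and ammonium formate in MeOH at rt leaves the benzyl ether untouched. The fallback comes back to the route at 11.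

Step 1. Iodination of the free triol may run on to higher iodination. The mono-iodide may also suffer oxidation or proto-deiodination during isolation. The fallback moves C–I bond formation onto an electronically attenuated arene. It sets out from 1, which is peracetylated first (Ac2O, pyridine) to benzene-1,3,5-triyl triacetate F3, a stable triester. F3 is then mono-iodinated by SEAr with an acid-activated iodonium source (N-iodosuccinimide, CF3CO2H–MeCN, rt). The first iodine, flanked by two acetoxy groups, should deactivate and crowd the ring enough to stop further substitution. The fallback bypasses 2 and comes back to the route at 3.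

Further compounds
F1 | step 5 | ethyl 3-[4-(benzyloxy)-3-hydroxyphenyl]-3-oxopropanoate | CCOC(=O)CC(=O)c1ccc(OCc2ccccc2)c(O)c1
F2 | step 6 | 4'-O-benzylluteolin 7,3'-bis(2,2,2-trichloroethyl sulfate) | O=c1cc(-c2ccc(OCc3ccccc3)c(OS(=O)(=O)OCC(Cl)(Cl)Cl)c2)oc2cc(OS(=O)(=O)OCC(Cl)(Cl)Cl)cc(O)c12
F3 | step 1 | benzene-1,3,5-triyl triacetate | CC(=O)Oc1cc(OC(C)=O)cc(OC(C)=O)c1
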